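A charge of 1.0 M of substrate stood against 5.0 mM of free catalyst, a factor of 200 between the two amounts, so even a rare loss per substrate could show in the catalyst.

substrate 1.0 M; reagent 1.20 M; free catalyst 5.0 mM; second catalyst 5.0 mM

    substrate + free catalyst → free catalyst + intermediate (k1 = 6.11 M⁻¹ s⁻¹)
    2 reagent → self-condensation product (k2 = 0.0325 M⁻¹ s⁻¹)
    substrate + free catalyst → spent catalyst (k3 = 0.00519 M⁻¹ s⁻¹)
    reagent + second catalyst + intermediate → second catalyst + target (k4 = 8.32 M⁻² s⁻¹)

- the form that holds most of the catalyst when 20 % of the substrate are converted (free catalyst / spent catalyst)
- its share of the catalyst then
- factor on the rate of making target when 20 % of the substrate are converted if free catalyst is charged twice over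
- factor on the rate when 20 % of the substrate are converted if free catalyst is charged at 50 mM instead

- a doubled species enters its step squared and goes two at a time
- "the catalyst" is free catalyst with its forms; second catalyst is a second catalyst
- charge of substrate (flask): 1.0 M

I asked first what the catalyst must have become by a given conversion, and I set two rates per free catalyst side by side, with the substrate as charged: 370 min⁻¹ for the step that gives intermediate and 0.31 min⁻¹ for the step that gives spent catalyst. Both steps run at a constant times c(substrate) times c(free catalyst), so the ratio of their rates, a selectivity factor, stayed the same throughout and time dropped out of the question. The spent catalyst formed for each substrate consumed was therefore the constant of the losing step over the sum of the two constants, 8.49 × 10⁻⁴, and I called this the loss per substrate. At 20 % conversion, 0.200 M of substrate had gone in this flask, so c(spent catalyst) came to 0.170 mM, which was 3.39 % of the catalyst, and free catalyst held more of it than spent catalyst, with 96.6 %. The loss per substrate says what the catalyst has become, not how fast target forms, so I committed to no number of my own for the two factors on the rate.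

The forecast named free catalyst at 96.6 % and gave factors of 1.31 and 1.71, with the remark “Reagent self-condensation is significant”.

The run gave free catalyst at 96.6 %, with 3.39 % as spent catalyst after 0.124 min, and factors of 1.31 and 1.72. In the same flask, with a fraction 0.7 of the substrate converted, the loss per substrate gives 88.1 % free catalyst and the run gave 88.1 %, while in the flask charged with 50 mM it gives 99.7 % at 20 % conversion and the run gave 99.7 %. In the flask charged with 5.0 mM, at 0.396 min, reagent went to self-condensation product 1.5 times as fast as it went to target. After 40.0 min that flask held 0 % of its reagent, and of the substrate charged, 35.6 % stood as target and 64.3 % as intermediate.

The numbers were set for the occasion; the result is computed.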